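**Retrosynthetic overview**

- Feature: ring A (C1–C4, C4a, C8a of the naphthol half) and ring D (C1'–C4', C4a', C8a' of the dihydro half) carry the same substituents (O at C1, acetyl at C2, methyl at C3) and differ only by one H2 across C1–C2. The target is therefore a C2-symmetric bis(dihydronaphthalenol) less one H2.
- Last disconnection: dehydrogenation of one C1 carbinol; the resulting 1(2H)-naphthalenone tautomerises to the ring A naphthol.
- Key disconnection: C1–C2 and C1'–C2' by a two-directional proline-catalysed dienamine aldol on a symmetric biaryl that carries, on each ring, a 3-formyl group and a 4-(2-methyl-4-oxopent-2-enyl) arm. Rings B and C are the arenes of the starting phenol; rings A and D are closed together, last.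
- Biaryl bond C7–C7': Stille coupling of two arm-bearing halves, an aryl bromide and the arylstannane made from it. Arm: lateral lithiation of the tert-butylimine of MOM-protected 3-bromo-6-methylsalicylaldehyde (from ortho-formylation of 2-bromo-5-methylphenol) and transposing addition to 4-methoxypent-3-en-2-one.

Key step: step 8

Assumption: the C7–C7' axis has only one non-hydrogen ortho substituent on each ring (8-OH, 8'-OH), so it rotates freely and is not a stereogenic element; C1' (S) and C2' (R) are the only stereocenters to control. Commercial 4-methoxypent-3-en-2-one is taken as the E isomer; its geometry is lost in step 4.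

**Route**

Step 1
Reactants: 1 2-bromo-5-methylphenol; 2 formaldehyde (as paraformaldehyde)
Product: 3 3-bromo-2-hydroxy-6-methylbenzaldehyde
Conditions: MgCl2, Et3N, (CH2O)n, MeCN, reflux; then 1 M HCl
Reagents that add atoms: none
Why: Magnesium-phenoxide-directed ortho-formylation (Casiraghi–Skattebøl reaction) is strictly ortho-selective and C6 is the only free ortho position, a second equivalent of formaldehyde acting as hydride acceptor for the intermediate benzylic alkoxide.

Step 2
Reactants: 3 3-bromo-2-hydroxy-6-methylbenzaldehyde
Product: 4 3-bromo-2-(methoxymethoxy)-6-methylbenzaldehyde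
Conditions: NaH, MOMCl, DMF, 0 °C → rt
Reagents that add atoms: chloromethyl methyl ether, COCCl
Why: Williamson etherification of the sodium phenoxide removes the acidic O–H and gives an acetal that is inert to the lithium amide base of step 4 and to the palladium-catalysed steps 5 and 6.

Step 3
Reactants: 4 3-bromo-2-(methoxymethoxy)-6-methylbenzaldehyde
Product: 5 (E)-N-tert-butyl-1-[3-bromo-2-(methoxymethoxy)-6-methylphenyl]methanimine
Conditions: t-BuNH2 (excess), 4 Å molecular sieves, toluene, 50 °C; filtered, concentrated, used crude
Reagents that add atoms: tert-butylamine, CC(C)(C)N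
Why: Condensation of the aldehyde with a primary amine (imine formation, the water being taken up by the sieves) masks the carbonyl group against the base of step 4, the bulky tert-butyl group shields C=N from nucleophiles and allows only the E imine, and the C=N bond acidifies the ortho methyl group for lateral metalation.

Step 4
Reactants: 5 (E)-N-tert-butyl-1-[3-bromo-2-(methoxymethoxy)-6-methylphenyl]methanimine; 6 (E)-4-methoxypent-3-en-2-one
Product: 9 3-bromo-2-(methoxymethoxy)-6-[(E)-2-methyl-4-oxopent-2-en-1-yl]benzaldehyde, via lateral lithio imine 7 (not isolated), via lithium alkoxide adduct 8 (not isolated)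
Conditions: lithium 2,2,6,6-tetramethylpiperidide (from 2,2,6,6-tetramethylpiperidine and n-BuLi), THF, −78 → −40 °C; 6, −78 °C; then 1 M HCl, THF, 0 °C
Reagents that add atoms: water, O
Why: Lateral lithiation of an o-tolualdehyde tert-butylimine with a hindered lithium amide gives the delocalised benzylic anion without the halogen–lithium exchange that an alkyllithium would cause at the aryl bromide, the anion adds 1,2 to the ketone of the vinylogous ester 6, and dilute acid then hydrolyses the imine and triggers a Stork–Danheiser-type transposition (loss of the tertiary hydroxyl, hydrolysis of the enol ether) to the β-benzyl enone, whose E geometry is the expected equilibrium one and is in any case erased in step 8.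

Step 5
Reactants: 9 3-bromo-2-(methoxymethoxy)-6-[(E)-2-methyl-4-oxopent-2-en-1-yl]benzaldehyde
Product: 10 2-(methoxymethoxy)-6-[(E)-2-methyl-4-oxopent-2-en-1-yl]-3-(trimethylstannyl)benzaldehyde
Conditions: Me3SnSnMe3 (1.2 equiv), Pd(PPh3)4 (5 mol%), toluene, 100 °C; carried out on half of the stock of 9
Reagents that add atoms: hexamethylditin, C[Sn](C)(C)[Sn](C)(C)C
Why: Palladium-catalysed stannylation of an aryl bromide with a distannane (oxidative addition to zerovalent palladium, Sn–Sn transmetalation, reductive elimination of the Ar–Sn bond) needs neither base nor nucleophile, so the aldehyde and the enolisable enone arm next to it should be left alone.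

Step 6
Reactants: 9 3-bromo-2-(methoxymethoxy)-6-[(E)-2-methyl-4-oxopent-2-en-1-yl]benzaldehyde; 10 2-(methoxymethoxy)-6-[(E)-2-methyl-4-oxopent-2-en-1-yl]-3-(trimethylstannyl)benzaldehyde
Product: 11 2,2'-bis(methoxymethoxy)-4,4'-bis[(E)-2-methyl-4-oxopent-2-en-1-yl]biphenyl-3,3'-dicarbaldehyde
Conditions: 9 (1.0 equiv), 10 (1.05 equiv), Pd2(dba)3 (5 mol%), AsPh3, CuI (20 mol%), NMP, 60 °C
Reagents that add atoms: none
Why: Stille cross-coupling (oxidative addition of bromide 9 to zerovalent palladium, copper-assisted transmetalation of stannane 10, reductive elimination) forms the biaryl bond that becomes C7–C7' under neutral conditions that should not enolise the arm toward the neighbouring aldehyde, each partner has only one ortho substituent, and adventitious homocoupling of either partner gives the same symmetric biaryl.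

Step 7
Reactants: 11 2,2'-bis(methoxymethoxy)-4,4'-bis[(E)-2-methyl-4-oxopent-2-en-1-yl]biphenyl-3,3'-dicarbaldehyde
Product: 12 2,2'-dihydroxy-4,4'-bis[(E)-2-methyl-4-oxopent-2-en-1-yl]biphenyl-3,3'-dicarbaldehyde
Conditions: NaHSO4·SiO2, CH2Cl2, rt
Reagents that add atoms: none
Why: Acid-catalysed acetal hydrolysis of aryl MOM ethers on NaHSO4-loaded silica is heterogeneous, mild and brief, which should leave the aldehyde and enone arms uncondensed.

Step 8
Reactants: 12 2,2'-dihydroxy-4,4'-bis[(E)-2-methyl-4-oxopent-2-en-1-yl]biphenyl-3,3'-dicarbaldehyde
Product: 15 (1S,1'S,2R,2'R)-2,2'-diacetyl-3,3'-dimethyl-1,1',2,2'-tetrahydro-[7,7'-binaphthalene]-1,1',8,8'-tetrol, via dienamine 13 (not isolated), via mono-aldol 14 (not isolated)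
Conditions: (R)-proline (30 mol% per arm), DMSO, 20 °C, 0.01 M; pH 7 buffer quench
Reagents that add atoms: none
Why: Proposed new method: (R)-proline condenses with the methyl ketone of an arm, the iminium ion loses the doubly activated benzylic proton at C4 to give the linear dienamine 13, whose α-carbon C2 adds to the neighbouring aldehyde carbon C1 before hydrolysis returns the catalyst, and the same cycle then closes the second arm of 14; this is an enamine aldol addition, and the closest known reaction type is the proline-catalysed intramolecular 6-enolexo aldolization of keto aldehydes, extended here to a dienamine from a β,β-disubstituted enone and to two closures on one biaryl. Each new ring (the later rings A and D) closes in the 6-(enolexo)-exo-trig mode, forming C1–C2 and C1'–C2'. The configuration at C1 and C1' is controlled by the carboxylic acid of the catalyst, which hydrogen-bonds the aldehyde oxygen and so delivers one aldehyde face to the enamine face on its own side; (R)-proline is chosen because, in the established acid-directed enamine transition-state model, the (S)-catalyst gives the mirror-image sense in the analogous anti-aldol of ketone (E)-enamines with aryl aldehydes. The configuration at C2 and C2' follows from the (E)-enamine geometry in a chair-like transition state with the aryl group of the aldehyde pseudo-equatorial, which gives the trans (anti) aldol, and C2 stays epimerisable through the enamine so that cis material can drain to the trans isomer expected to be more stable. The step needs regioselectivity for the α-carbon and chemoselectivity for addition over dehydration or intermolecular aldolization: the ortho relation of aldehyde and arm secures the first (attack through the γ-carbon or the methyl carbon would need a four- or an eight-membered ring), and neutral conditions, high dilution and an early quench are meant to secure the second. Because the two closures are independent, mismatched closures should end up mainly in a separable meso-type diastereomer, which raises the enantiopurity of the C2-symmetric product.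

Step 9
Reactants: 15 (1S,1'S,2R,2'R)-2,2'-diacetyl-3,3'-dimethyl-1,1',2,2'-tetrahydro-[7,7'-binaphthalene]-1,1',8,8'-tetrol
Product: 17 1-[(1'S,2'R)-2'-acetyl-1,1',8,8'-tetrahydroxy-3,3'-dimethyl-1',2'-dihydro-[7,7'-binaphthalen]-2-yl]ethan-1-one (CNP0298944.1), via naphthalen-1(2H)-one 16 (not isolated)
Conditions: activated MnO2, CH2Cl2, 0 °C, stopped at partial conversion; recovered 15 recycled
Reagents that add atoms: none
Why: Activated MnO2 oxidises benzylic (here o-hydroxybenzylic) carbinols under neutral conditions, and the resulting 2-acetyl-1(2H)-naphthalenone 16 is a cyclic β-diketone whose enol is the aromatic naphthol of ring A, so tautomerisation is spontaneous and irreversible; the two carbinols of C2-symmetric 15 are homotopic, so either gives 17, C1' and C2' of the untouched half are not affected, and stopping early limits oxidation of the second carbinol.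

**Compound list**

1 | 2-bromo-5-methylphenol | Cc1ccc(Br)c(O)c1 | starting material
2 | formaldehyde (used as paraformaldehyde) | C=O | starting material
3 | 3-bromo-2-hydroxy-6-methylbenzaldehyde | Cc1ccc(Br)c(O)c1C=O | intermediate
4 | 3-bromo-2-(methoxymethoxy)-6-methylbenzaldehyde | Cc1ccc(Br)c(OCOC)c1C=O | intermediate
5 | (E)-N-tert-butyl-1-[3-bromo-2-(methoxymethoxy)-6-methylphenyl]methanimine | Cc1ccc(Br)c(OCOC)c1/C=N/C(C)(C)C | intermediate
6 | (E)-4-methoxypent-3-en-2-one | CO/C(C)=C/C(C)=O | starting material
7 | laterally lithiated imine (benzylic lithium derivative of 5) | [Li]Cc1ccc(Br)c(OCOC)c1/C=N/C(C)(C)C | intermediate (not isolated)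
8 | lithium alkoxide adduct: benzylic carbon of 7 bonded to C2 of 6 as a tertiary alkoxide, enol ether and imine retained (racemic at the carbinol carbon) | CO/C(C)=C/C(C)([O-])Cc1ccc(Br)c(OCOC)c1/C=N/C(C)(C)C.[Li+] | intermediate (not isolated)
9 | 3-bromo-2-(methoxymethoxy)-6-[(E)-2-methyl-4-oxopent-2-en-1-yl]benzaldehyde | O=Cc1c(C/C(C)=C/C(C)=O)ccc(Br)c1OCOC | intermediate
10 | 2-(methoxymethoxy)-6-[(E)-2-methyl-4-oxopent-2-en-1-yl]-3-(trimethylstannyl)benzaldehyde | O=Cc1c(C/C(C)=C/C(C)=O)ccc([Sn](C)(C)C)c1OCOC | intermediate
11 | 2,2'-bis(methoxymethoxy)-4,4'-bis[(E)-2-methyl-4-oxopent-2-en-1-yl]biphenyl-3,3'-dicarbaldehyde | O=Cc1c(C/C(C)=C/C(C)=O)ccc(c1OCOC)-c1ccc(C/C(C)=C/C(C)=O)c(C=O)c1OCOC | intermediate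
12 | 2,2'-dihydroxy-4,4'-bis[(E)-2-methyl-4-oxopent-2-en-1-yl]biphenyl-3,3'-dicarbaldehyde | O=Cc1c(C/C(C)=C/C(C)=O)ccc(c1O)-c1ccc(C/C(C)=C/C(C)=O)c(C=O)c1O | intermediate (key-step precursor)
13 | dienamine of one arm of 12 with (R)-proline (N–C(CH3)=CH–C(CH3)=CH–Ar, E at the enamine bond, aryl cis to C2) | OC(=O)[C@H]1CCCN1/C(C)=C/C(C)=C\c1ccc(-c2ccc(C/C(C)=C/C(C)=O)c(C=O)c2O)c(O)c1C=O | intermediate (not isolated)
14 | mono-aldol: (1S,2R)-2-acetyl-1,8-dihydroxy-3-methyl-1,2-dihydronaphthalen-7-yl joined to the unchanged aldehyde–enone ring | Oc1c(-c2ccc(C/C(C)=C/C(C)=O)c(C=O)c2O)ccc2c1[C@@H](O)[C@H](C(C)=O)C(C)=C2 | intermediate (not isolated)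
15 | (1S,1'S,2R,2'R)-2,2'-diacetyl-3,3'-dimethyl-1,1',2,2'-tetrahydro-[7,7'-binaphthalene]-1,1',8,8'-tetrol | Oc1c(-c2ccc3c(c2O)[C@@H](O)[C@H](C(C)=O)C(C)=C3)ccc2c1[C@@H](O)[C@H](C(C)=O)C(C)=C2 | intermediate (key-step product)
16 | 2-acetyl-8-hydroxy-3-methylnaphthalen-1(2H)-one joined at C7 to the (1S,2R)-dihydronaphthalenol half (C2 of the ketone half as in 15, lost on enolisation) | Oc1c(-c2ccc3c(c2O)[C@@H](O)[C@H](C(C)=O)C(C)=C3)ccc2c1C(=O)[C@H](C(C)=O)C(C)=C2 | intermediate (not isolated)
17 | 1-[(1'S,2'R)-2'-acetyl-1,1',8,8'-tetrahydroxy-3,3'-dimethyl-1',2'-dihydro-[7,7'-binaphthalen]-2-yl]ethan-1-one (CNP0298944.1) | CC(=O)c1c(C)cc2ccc(-c3ccc4c(c3O)[C@@H](O)[C@H](C(C)=O)C(C)=C4)c(O)c2c1O | target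

**Step count**

Total steps: 9. Longest linear sequence: 9 (1 → 3 → 4 → 5 → 9 → 10 → 11 → 12 → 15 → 17; 2 and 6 are commercial inputs, and 9 enters step 6 a second time as the partner of 10).

**Steps most likely to fail**

1. Step 8 (proposed new method).
What may go wrong:
- slow or incomplete dienamine formation from the conjugated, β,β-disubstituted enone;
- poor facial selectivity if the phenol-activated aldehyde reacts without guidance by the acid of the catalyst;
- loss of water from the aldol with aromatisation to a 1-deoxy naphthalene;
- reversibility.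

If only the facial sense is opposite to the model, (S)-proline is used instead.

Fallback (known chemistry), setting out from 12: the rings are closed without a chiral catalyst as lithium dienolate aldol additions. LiN(SiMe3)2 (slightly less than four equivalents, two of them taken up by the phenols) in THF, −78 → −40 °C, lets the enolates equilibrate to the extended dienolate, the only one that can cyclise. The chelated lithium aldolates are quenched cold with AcOH. This should give 15 as a racemate with its (1R,1'R,2S,2'S)-enantiomer F1, together with the meso-type (1S,2R,1'R,2'S)-diastereomer F2. F2 is removed on silica and 15 is separated from F1 by preparative HPLC on a chiral stationary phase. The route is rejoined at 15.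

2. Step 9.
What may go wrong:
- oxidation running on to the second, equally reactive carbinol;
- oxidative degradation of the free phenol and naphthol groups;
- dehydration of the remaining aldol unit on the oxide surface.

Fallback, setting out from 15: one half is masked before the oxidation. t-Bu2Si(OTf)2 (one equivalent), 2,6-lutidine, CH2Cl2, −40 °C should bridge O1 and O8 of one half as a six-membered cyclic di-tert-butylsilylene, giving the mono-silylene F3 beside the bis-silylene F4 and unreacted 15. Both are returned to the pool, F4 after HF·pyridine. With the second carbinol blocked, the free carbinol of F3 is oxidised to completion with excess MnO2 to the silylene-protected naphthol F5. HF·pyridine in THF/pyridine at 0 °C then removes the silylene and gives 17, where the route is rejoined. The statistical event becomes a reversible protection, so no material is lost to over-oxidation.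

3. Step 4.
What may go wrong:
- proton transfer from the enolisable enone 6 to the basic benzylic anion instead of addition;
- conjugate addition–elimination in the flask, which frees an enone whose dienolate can close on the imine and aromatise;
- acid-induced aldol condensation of arm and aldehyde during the transposition work-up.

Fallback, setting out from 5: after 7 is formed as in step 4, it is transmetalated with ZnBr2 (THF, −78 → 0 °C) to the benzylzinc bromide F6. F6 is coupled in a Negishi reaction (Pd(PPh3)4, zerovalent palladium, THF, 0 °C → rt) with (E)-4-oxopent-2-en-2-yl trifluoromethanesulfonate F7, made from pentane-2,4-dione with Tf2O and base. The activated vinyl triflate should add to palladium far faster than the electron-rich, ortho-alkoxy aryl bromide at this temperature. The coupled imine F8 is hydrolysed with a pH 5 acetate buffer to 9, where the route is rejoined. The non-basic benzylzinc cannot deprotonate its partner, the enone is formed directly with retention of the E geometry, and no strong acid is needed.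

**Further compounds**

F1 | step 8 | (1R,1'R,2S,2'S)-2,2'-diacetyl-3,3'-dimethyl-1,1',2,2'-tetrahydro-[7,7'-binaphthalene]-1,1',8,8'-tetrol (enantiomer of 15) | Oc1c(-c2ccc3c(c2O)[C@H](O)[C@@H](C(C)=O)C(C)=C3)ccc2c1[C@H](O)[C@@H](C(C)=O)C(C)=C2
F2 | step 8 | (1S,2R,1'R,2'S)-2,2'-diacetyl-3,3'-dimethyl-1,1',2,2'-tetrahydro-[7,7'-binaphthalene]-1,1',8,8'-tetrol (meso-type diastereomer) | Oc1c(-c2ccc3c(c2O)[C@H](O)[C@@H](C(C)=O)C(C)=C3)ccc2c1[C@@H](O)[C@H](C(C)=O)C(C)=C2
F3 | step 9 | mono(di-tert-butylsilylene) of 15, bridging O1 and O8 of one half | Oc1c(-c2ccc3c4c2O[Si](C(C)(C)C)(C(C)(C)C)O[C@H]4[C@H](C(C)=O)C(C)=C3)ccc2c1[C@@H](O)[C@H](C(C)=O)C(C)=C2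
F4 | step 9 | bis(di-tert-butylsilylene) of 15 | CC(C)(C)[Si]1(C(C)(C)C)Oc2c(-c3ccc4c5c3O[Si](C(C)(C)C)(C(C)(C)C)O[C@H]5[C@H](C(C)=O)C(C)=C4)ccc3c2[C@@H](O1)[C@H](C(C)=O)C(C)=C3
F5 | step 9 | 17 with O1' and O8' of the dihydro half bridged by di-tert-butylsilylene | Oc1c(-c2ccc3c4c2O[Si](C(C)(C)C)(C(C)(C)C)O[C@H]4[C@H](C(C)=O)C(C)=C3)ccc2cc(C)c(C(C)=O)c(O)c12
F6 | step 4 | benzylzinc bromide from 7 (imine and aryl bromide retained) | Br[Zn]Cc1ccc(Br)c(OCOC)c1/C=N/C(C)(C)C
F7 | step 4 | (E)-4-oxopent-2-en-2-yl trifluoromethanesulfonate | CC(=O)/C=C(\C)OS(=O)(=O)C(F)(F)F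
F8 | step 4 | N-tert-butylimine of 9 | CC(=O)/C=C(\C)Cc1ccc(Br)c(OCOC)c1/C=N/C(C)(C)C
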